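## Retrosynthetic overview
1. The target is an achiral 2,3-dialkylmaleic anhydride. No ring is formed: its only ring, the five-membered anhydride, is bought intact as citraconic anhydride and kept throughout.
2. Last disconnection: the ring C=C comes from sulfoxide syn-elimination of a 2-methyl-2-(2-pyridylthio)-3-alkylsuccinic anhydride.
3. Key C–C disconnection: the ring carbon–chain bond comes from the primary AcO(CH2)14 radical adding to citraconic anhydride (Barton decarboxylative addition with pyridylthio transfer).
4. The radical precursor is 15-acetoxypentadecanoic acid, whose extra carbon leaves as CO2. It is made by O-acetylation of commercial 15-hydroxypentadecanoic acid.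

Assumption: the SMILES holds no stereocentre and its one C=C is locked Z by the ring, so the compound is achiral and "single enantiomer" calls for no stereocontrol.

## Route

Step 1
Reactants: 1 15-hydroxypentadecanoic acid
Product: 2 15-acetoxypentadecanoic acid
Conditions: Ac2O (2 equiv), pyridine, cat. DMAP, 0 °C → rt, 6 h; H2O quench, 1 M HCl work-up
Reagents that add atoms: acetic anhydride, CC(=O)OC(C)=O
Why: DMAP/pyridine-catalysed O-acylation of the unhindered primary alcohol is fast, the carboxylic acid comes back free after the aqueous quench, and no stereocentre is involved.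

Step 2
Reactants: 2 15-acetoxypentadecanoic acid; 3 citraconic anhydride (3-methylfuran-2,5-dione, 5 equiv)
Product: 5 14-[4-methyl-2,5-dioxo-4-(pyridin-2-ylsulfanyl)oxolan-3-yl]tetradecyl acetate (racemic diastereomer mixture mainly trans; used crude), via Barton ester 4 (not isolated)
Conditions: 1-hydroxypyridine-2(1H)-thione (1.1 equiv), DCC (1.1 equiv), CH2Cl2, 0 °C → rt, 2 h, dark; then 3, hν (500 W tungsten lamp), 10–15 °C, 45 min; filter, strip excess 3 under high vacuum
Reagents that add atoms: 1-hydroxypyridine-2(1H)-thione (2-mercaptopyridine N-oxide), ON1C=CC=CC1=S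
Why: DCC esterification gives the O-acyl thiohydroxamate, and its visible-light Barton radical decarboxylation releases the nucleophilic primary C14 radical, which adds Giese-fashion to the unsubstituted carbon of electron-poor 3; the tertiary adduct radical then carries the chain by taking the 2-pyridylthio group from 4 mainly anti to the new chain, and both new stereocentres are racemic and are erased in step 3.

Step 3
Reactants: 5 14-[4-methyl-2,5-dioxo-4-(pyridin-2-ylsulfanyl)oxolan-3-yl]tetradecyl acetate
Product: 7 Aspergillus acid E, 14-(4-methyl-2,5-dioxo-2,5-dihydrofuran-3-yl)tetradecyl acetate, via sulfoxide 6 (not isolated)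
Conditions: mCPBA (1.05 equiv, pre-dried in CH2Cl2 over MgSO4), CH2Cl2, 0 °C, 30 min; solvent swap to PhMe, 80 °C, 1 h; SiO2 chromatography
Reagents that add atoms: mCPBA (3-chloroperoxybenzoic acid), OOC(=O)c1cccc(Cl)c1 (its oxygen atom sits in 6 and leaves again in the elimination; no reagent atom stays in 7)
Why: Chemoselective sulfide-to-sulfoxide oxidation followed by thermal sulfoxide syn-elimination (Ei) removes the activated C3–H, which is cis to sulfur in the major diastereomer, and gives the conjugated tetrasubstituted maleic anhydride; the acetate, the anhydride and the electron-poor alkene are inert to the peracid, and the ring fixes the alkene geometry with no stereocentre left to set.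

## Compound list
1 | 15-hydroxypentadecanoic acid | OCCCCCCCCCCCCCCC(=O)O | starting material
2 | 15-acetoxypentadecanoic acid | CC(=O)OCCCCCCCCCCCCCCC(=O)O | intermediate
3 | citraconic anhydride (3-methylfuran-2,5-dione) | CC1=CC(=O)OC1=O | starting material
4 | Barton ester, 2-thioxopyridin-1(2H)-yl 15-acetoxypentadecanoate | CC(=O)OCCCCCCCCCCCCCCC(=O)ON1C=CC=CC1=S | intermediate (not isolated)
5 | 14-[4-methyl-2,5-dioxo-4-(pyridin-2-ylsulfanyl)oxolan-3-yl]tetradecyl acetate (racemic, diastereomer mixture, so drawn flat) | CC(=O)OCCCCCCCCCCCCCCC1C(=O)OC(=O)C1(C)Sc1ccccn1 | intermediate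
6 | 14-[4-methyl-2,5-dioxo-4-(pyridin-2-ylsulfinyl)oxolan-3-yl]tetradecyl acetate (stereoisomer mixture, so drawn flat) | CC(=O)OCCCCCCCCCCCCCCC1C(=O)OC(=O)C1(C)S(=O)c1ccccn1 | intermediate (not isolated)
7 | Aspergillus acid E, 14-(4-methyl-2,5-dioxo-2,5-dihydrofuran-3-yl)tetradecyl acetate (achiral) | CC(=O)OCCCCCCCCCCCCCCC1=C(C)C(=O)OC1=O | target

## Step count and risks
Total step count: 3. Longest linear sequence: 3 (1 → 2 → 5 → 7).

**Most likely to fail, first: step 2.**
- Risk: the primary radical can be caught by the thiocarbonyl of 4 before it reaches 3, which gives only the decarboxylated sulfide. Compound 4 is also sensitive to light and moisture.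
- Fallback: it sets out from 2, with 3 as partner, and comes back at 7. It separates C–C bond formation from installation of the alkene.
- Acid 2 is coupled with N-hydroxyphthalimide (DIC, cat. DMAP, CH2Cl2) to the bench-stable redox-active ester 1,3-dioxoisoindolin-2-yl 15-acetoxypentadecanoate F1.
- A reductive photoredox Giese addition to 3 (cat. Ru(bpy)3(PF6)2, Hantzsch ester, CH2Cl2, blue LED) then gives the saturated anhydride 14-(4-methyl-2,5-dioxooxolan-3-yl)tetradecyl acetate F2 as a diastereomer mixture.
- Soft double enolisation (TMSOTf 2.2 equiv, Et3N, CH2Cl2, 0 °C) gives 14-[4-methyl-2,5-bis(trimethylsilyloxy)furan-3-yl]tetradecyl acetate F3.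
- Br2 (1 equiv, CH2Cl2, −78 °C) oxidises F3 directly to 7.

**Second: step 3.**
- Risk: the minor diastereomer of 5 has C3–H anti to sulfur and can eliminate only toward the methyl group, giving an exocyclic alkene.
- Risk: wet peracid can open the anhydride, and over-oxidation at sulfur or at the pyridine nitrogen wastes material.
- Fallback: it sets out from 5 and comes back at 7 without any oxidation. Compound 5 is treated with Et3N (1.5 equiv, THF, rt → 40 °C).
- Rationale: C3–H is α to one carbonyl and the pyridylthio group is β to it, so an E1cB retro-thia-Michael elimination takes place from either diastereomer. The same base moves any exocyclic alkene into the ring.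
- Work-up: a 1 M HCl wash removes the base and re-closes any opened anhydride. This fallback makes no new compound (F0).

**Third: step 1.**
- Risk: the free acid can be activated by Ac2O and acylate the alcohol of a second molecule, giving ester oligomers. Compound 1 is also poorly soluble.
- Fallback: it sets out from 1 and comes back at 2 by masking the acid first.
- BnBr and KHCO3 in DMF give benzyl 15-hydroxypentadecanoate F4.
- Ac2O in pyridine gives benzyl 15-acetoxypentadecanoate F5.
- Hydrogenolysis (H2, Pd/C, EtOAc) frees acid 2 without touching the acetate.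

## Further compounds
F1 | step 2 | 1,3-dioxoisoindolin-2-yl 15-acetoxypentadecanoate | CC(=O)OCCCCCCCCCCCCCCC(=O)ON1C(=O)c2ccccc2C1=O
F2 | step 2 | 14-(4-methyl-2,5-dioxooxolan-3-yl)tetradecyl acetate (diastereomer mixture) | CC(=O)OCCCCCCCCCCCCCCC1C(C)C(=O)OC1=O
F3 | step 2 | 14-[4-methyl-2,5-bis(trimethylsilyloxy)furan-3-yl]tetradecyl acetate | CC(=O)OCCCCCCCCCCCCCCc1c(C)c(O[Si](C)(C)C)oc1O[Si](C)(C)C
F0 | step 3 | none | none
F4 | step 1 | benzyl 15-hydroxypentadecanoate | OCCCCCCCCCCCCCCC(=O)OCc1ccccc1
F5 | step 1 | benzyl 15-acetoxypentadecanoate | CC(=O)OCCCCCCCCCCCCCCC(=O)OCc1ccccc1
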